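## Structural features

- The target is a bicyclo[3.3.1]nonane-2,4,9-trione. Ring A (C1–C2–C3–C4–C5–C9) is an enolised 1,3-diketone carrying the 3,4-dihydroxybenzoyl group on C3. Ring B (C1–C9–C5–C6–C7–C8) is a cyclohexanone. The rings share C1, C9 and C5.
- There are four stereocentres. C1 and C5 are quaternary bridgeheads, each with a prenyl group. C7 carries H and prenyl. C8 is quaternary with methyl and 4-methylpent-3-enyl (homoprenyl). C1, C8 and C7 are contiguous, and C1–C8 joins two fully substituted carbons.
- The C7 prenyl group is endo: it lies on the face of ring B that carries the C2–C4 bridge. It is cis to the C8 methyl and trans to the C8 homoprenyl chain.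
- Fragile groups: four trisubstituted alkenes (acid cyclises them onto the enol; no ozonolysis, hydrogenation or strong acid late), an air-sensitive catechol, and a β-triketone open to retro-Claisen cleavage.
- The real difficulty is the crowded C9 region (C1, C5, C8 all quaternary), the C1–C8 bond, the endo relation of C7 to the cage, and absolute control without any heteroatom stereocentre.
- The key step exploits the unit C8–C1(–C9=O): an α-branched bridging ketone is the product pattern of a 1,2-shift of C8 from a C9 carbinol to C1. In ring A, C1 is the γ-carbon of the vinylogous ester C4(=O)–C3=C2(OMe)–C1, which makes it both the aldol nucleophile and the site of oxidation.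

## Logic of the disconnections

**25 ⇒ 24.** The C2 O–CH3 bond and the two aryl O–Si bonds are cut (added in the reverse sense). This masks the acidic enol and the catechol so that organolithium chemistry is possible on the cage. The forward step must be basic and oxygen-free; acid would cyclise prenyl groups onto the enol.

**24 ⇒ 22 + 13.** The C1–CH2 (prenyl) bond is cut. C1 is a bridgehead, so its configuration is dictated by the cage and the substituent can come last as an electrophile. The forward step must deprotonate a hindered bridgehead C–H next to quaternary C8.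

**22 ⇒ 17 + 20.** The C3–C(=O)Ar bond is cut. This removes the whole aryl ketone and leaves a C3–H vinylogous ester. The forward step needs site-selective C3 metalation in the presence of the C1–H.

**17 ⇒ 14 (key).** C1–C8 and C1–C9 are cut and C8–C9 is re-formed. The cage collapses to a monocyclic cyclopentanone in which C9 is the ring carbonyl between C8 and C5, and C1 is the γ-methyl of a 3-methoxybut-2-enoyl group on C5. One sentence for the route: a vinylogous aldol closure telescoped with an iodine(III)-triggered semipinacol ring enlargement converts acylcyclopentanone 14 into the bicyclo[3.3.1]nonane 17. The gain is from a bridged bicycle with three quaternary centres around C9 to a cyclopentanone with three stereocentres that are accessible by enolate chemistry. The demands are that the acyl arm on C5 is cis to the C7 prenyl group (this becomes 7-endo) and that C8, not C5, migrates.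

**14 ⇒ 12 + 13.** The C5–CH2 (prenyl) bond is cut. Prenyl must be the second of the two C5 substituents to enter, so that it arrives anti to the C7 side chain and leaves the acyl arm cis to it. The forward step must be C-selective and face-selective.

**12 ⇒ 9 + 11, and 11 ⇒ 10.** The C5–C4 bond is cut. C5 is the only enolisable position of 9 because C8 is quaternary, so regiochemistry is not an issue. The acyl donor carries C4, C3, C2 and C1 with the enol ether already in the correct regiochemistry.

**9 ⇒ 8 ⇒ 5 + 6 ⇒ 1 + 2.** The alkene of the C7 side chain is shifted by one position, then the C8–CH2 (homoprenyl) and C7–CH2 bonds are cut. A prenyl Grignard cannot be used in a catalytic asymmetric conjugate addition, so its homoallylic isomer is added and isomerised afterwards. The forward steps must set C7 by catalyst control and C8 by trans-alkylation of the regiodefined enolate.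

**20 ⇒ 19 ⇒ 18.** The C–Cl and O–Si bonds are cut back to the commercial acid.

## Other disconnections considered

**Alternative 1:** This is the first that comes to mind: cut C1–C2 and C4–C5, the α,α'-bis-acylation of a ring-B enol ether with malonyl dichloride. Forward, enol ether A1 would give trione A2, followed by C3 aroylation. The second acylation would have to occur at C1, a tertiary carbon next to quaternary C8, in a ring closure that is inherently low-yielding. The malonyl unit would also have to bridge the ring-B face that carries the C7 prenyl group (1,3-diaxial to it), whereas the less hindered face leads to the 7-exo series. A1 itself needs a long, stereocontrolled cyclohexanone synthesis. The chosen plan sets the endo relation by an ordinary anti-alkylation on a five-membered ring.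

**Alternative 2:** Cut C5–C6 and C1–C8, the dearomative alkylation–annulation of an acylphloroglucinol. Forward, A3 and the bis-electrophile A4 would give A5 by alkylation then intramolecular Michael addition. C8 would be formed by attack on a β,β-disubstituted enal whose only stereochemical information is alkene geometry. The C7 formyl group is epimerisable and should settle exo. Absolute control would rest on a chiral ion pair. The aldehyde would still need a homologation–olefination sequence to become prenyl. The chosen plan fixes C7 and C8 before the cage exists and needs no C7 adjustment.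

**Alternative 3:** Cut C2–C3, an intramolecular Claisen (Dieckmann-type) closure of ring A on a fully substituted cyclohexanone. Forward, A6 would give A2. Both α-carbons of A6 must be made quaternary by successive acylation and alkylation, one of them next to C8. The ester and acetyl groups must end up cis-diaxial and syn to the C7 prenyl group. The closure runs under alkoxide conditions that also reverse it by retro-Claisen. The route is longer, with three face-selective enolate steps on a six-membered ring instead of one on a five-membered ring.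

Key step: step 7

## Remarks

- The target is an enolised β-triketone. The tautomer in the given SMILES (C2=O, C4–OH) and the one first released in step 12 (C2–OH, C4=O) interconvert by proton shift and are the same compound.
- Target numbering (C1–C9 of the cage) is used for the carbons of all intermediates.
- Numbered compounds are listed as reactants. "Reagents that add atoms" lists unnumbered reagents only.

## Steps

Step 1
Reactants: 1 2-methylcyclopent-2-en-1-one; 2 4-bromo-2-methylbut-1-ene
Product: 5 (S)-trimethyl{[2-methyl-3-(3-methylbut-3-en-1-yl)cyclopent-1-en-1-yl]oxy}silane, via Grignard reagent 3 (not isolated), via magnesium enolate 4 (not isolated)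
Conditions: Mg, Et2O; then Cu(OTf)2 (3 mol %), chiral alkoxy-NHC imidazolinium precursor (4 mol %, enantiomer giving (S)-5), 1, Et2O, 0 °C; then TMSCl, Et3N, DMPU, 0 °C → rt
Reagents that add atoms: chlorotrimethylsilane, C[Si](C)(C)Cl
Why: Copper–NHC-catalysed asymmetric conjugate addition of a primary alkyl Grignard reagent to an α-substituted cyclic enone with enolate trapping; the chiral copper complex selects the enone face and sets C7, and silylation fixes the tetrasubstituted enolate regiochemistry. The homoallylic Grignard is used because a prenyl Grignard would add 1,2 with allylic transposition.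

Step 2
Reactants: 5 (S)-silyl enol ether; 6 5-iodo-2-methylpent-2-ene
Product: 8 (2R,3S)-2-methyl-3-(3-methylbut-3-en-1-yl)-2-(4-methylpent-3-en-1-yl)cyclopentan-1-one, via lithium enolate 7 (not isolated)
Conditions: MeLi, THF, 0 °C; then 6, DMPU, −78 → 0 °C
Reagents that add atoms: none
Why: MeLi cleaves the silyl enol ether to the regiodefined lithium enolate, and SN2 alkylation by the primary iodide should occur anti to the C7 side chain. This sets quaternary C8 with methyl cis and homoprenyl trans to the C7 substituent.

Step 3
Reactants: 8 (2R,3S)-ketone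
Product: 9 (2R,3R)-2-methyl-3-(3-methylbut-2-en-1-yl)-2-(4-methylpent-3-en-1-yl)cyclopentan-1-one
Conditions: Co(salen-tBu,tBu)Cl (3 mol %), PhSiH3 (6 mol %), benzene, rt
Reagents that add atoms: none
Why: Cobalt-hydride hydrogen-atom-transfer alkene isomerisation moves the 1,1-disubstituted alkene by one position into the more stable trisubstituted (prenyl) position. The ketone and the existing trisubstituted alkene should be inert and no stereocentre is touched (the descriptor at C3 changes only by CIP priority).

Step 4
Reactants: 10 (E)-3-methoxybut-2-enoic acid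
Product: 11 (E)-3-methoxybut-2-enoyl chloride
Conditions: (COCl)2, DMF (cat.), CH2Cl2, 0 °C → rt; used crude
Reagents that add atoms: oxalyl chloride, ClC(=O)C(Cl)=O
Why: Standard acid chloride formation via the Vilsmeier-type chloroiminium; the E geometry (methyl cis to the carbonyl, as needed for ring A) is retained.

Step 5
Reactants: 9 (2R,3R)-ketone; 11 acid chloride
Product: 12 (2R,3S)-5-[(E)-3-methoxybut-2-enoyl]-2-methyl-3-(3-methylbut-2-en-1-yl)-2-(4-methylpent-3-en-1-yl)cyclopentan-1-one (C5 epimers/enol forms)
Conditions: MgBr2·OEt2, i-Pr2NEt, CH2Cl2, 0 °C → rt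
Reagents that add atoms: none
Why: Soft-enolisation Claisen-type C-acylation; C5 is the only enolisable position (C8 is quaternary) and the chelated magnesium enolate is acylated on carbon, the product being drained as its magnesium diketonate. The C5 configuration is not yet fixed.

Step 6
Reactants: 12 β-diketone; 13 1-bromo-3-methylbut-2-ene (prenyl bromide)
Product: 14 (2R,3S,5S)-5-[(E)-3-methoxybut-2-enoyl]-2-methyl-3,5-bis(3-methylbut-2-en-1-yl)-2-(4-methylpent-3-en-1-yl)cyclopentan-1-one
Conditions: K2CO3, n-Bu4NI (cat.), acetone, 40 °C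
Reagents that add atoms: none
Why: C-alkylation of a cyclic β-diketone enolate with an allylic bromide. The electrophile should enter the ring face opposite the C7 prenyl group and its cis C8 methyl, which sets C5 with the acyl arm cis to the C7 prenyl group (the relation that becomes 7-endo).

Step 7
Reactants: 14 acylcyclopentanone
Product: 17 (1R,5S,7S,8R)-2-methoxy-8-methyl-5,7-bis(3-methylbut-2-en-1-yl)-8-(4-methylpent-3-en-1-yl)bicyclo[3.3.1]non-2-ene-4,9-dione, via ketol 15 (not isolated), via iodane 16 (not isolated)
Conditions: KOH, MeOH, 0 °C → rt until 14 is consumed; then PhI(OAc)2, 0 °C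
Reagents that add atoms: none
Why: Methoxide/hydroxide reversibly deprotonates the γ-methyl of the vinylogous ester, and the dienolate closes ring A by a 6-(enolendo)-exo-trig vinylogous aldol addition to the non-enolisable cyclopentanone carbonyl (new C1–C9 bond); the four-atom tether on C5 allows only the cis-fused ketol 15. Renewed γ-deprotonation gives the ring dienolate, which attacks PhI(OMe)2 (formed in situ) at C1 to give iodane 16. The C9 alkoxide then drives a semipinacol 1,2-shift of C8 from C9 to C1 with loss of PhI, which forms the C1–C8 bond, unmasks the C9 ketone and enlarges the cyclopentane to ring B. The closest known reaction type is the iodine(III)-mediated oxidative semipinacol ring expansion of hydroxy-hydrindenone vinylogous esters to bicyclo[3.3.1]nonanes. Ring A is closed by the aldol; ring B is not closed but grows from five to six members by the suprafacial shift, which can only give the 1,3-diaxially bridged cage. C1 is the only new stereocentre and is fixed by C5 through the cis fusion and the shift (retention at C8, inversion at C1); because the acyl arm of 14 is cis to the C7 prenyl group, the C2–C4 bridge ends up syn to it. The step needs γ- rather than α-attack of the dienolate on iodine, and migration of C8 rather than C5: C8 is a fully alkylated carbon that can sit axial and anti to the C1–I bond, whereas C5 is α to the C4 carbonyl and its shift would contract ring A. It also needs the 1,3-diketone of 14 to survive methoxide, which is plausible because C9 is shielded by two quaternary neighbours and C4 is a deactivated vinylogous ester carbonyl.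

Step 8
Reactants: 18 3,4-dihydroxybenzoic acid
Product: 19 tert-butyldimethylsilyl 3,4-bis[(tert-butyldimethylsilyl)oxy]benzoate
Conditions: TBSCl (3.5 equiv), imidazole, DMF, rt
Reagents that add atoms: tert-butyldimethylsilyl chloride, CC(C)(C)[Si](C)(C)Cl
Why: Standard exhaustive silylation of the phenols and the acid; silyl ethers are chosen because they tolerate organolithiums and are removed by base, not acid.

Step 9
Reactants: 19 tris-silyl compound
Product: 20 3,4-bis[(tert-butyldimethylsilyl)oxy]benzoyl chloride
Conditions: (COCl)2, DMF (cat.), CH2Cl2, 0 °C → rt; used crude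
Reagents that add atoms: oxalyl chloride, ClC(=O)C(Cl)=O
Why: Direct conversion of a silyl ester into the acid chloride with oxalyl chloride/DMF under neutral conditions; no HCl is released, so the aryl silyl ethers should survive.

Step 10
Reactants: 17 bicyclic vinylogous ester; 20 aroyl chloride
Product: 22 3-{3,4-bis[(tert-butyldimethylsilyl)oxy]benzoyl}-2-methoxy-8-methyl-5,7-bis(3-methylbut-2-en-1-yl)-8-(4-methylpent-3-en-1-yl)bicyclo[3.3.1]non-2-ene-4,9-dione (stereocentres as in 17), via vinyllithium 21 (not isolated)
Conditions: LiTMP, THF, −78 °C; then 20, −78 → −40 °C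
Reagents that add atoms: none
Why: Directed α-lithiation of a β-methoxy enone (vinyl C3–H flanked by OMe and C=O, chelated vinyllithium) followed by acylation. The C1 bridgehead C–H, which is only γ to the enone carbonyl and sits next to quaternary C8, is expected to be removed more slowly; no stereocentre is formed.

Step 11
Reactants: 22 C3-aroyl compound; 13 1-bromo-3-methylbut-2-ene
Product: 24 3-{3,4-bis[(tert-butyldimethylsilyl)oxy]benzoyl}-2-methoxy-8-methyl-1,5,7-tris(3-methylbut-2-en-1-yl)-8-(4-methylpent-3-en-1-yl)bicyclo[3.3.1]non-2-ene-4,9-dione (stereocentres as in the target), via bridgehead organolithium 23 (not isolated)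
Conditions: LiTMP, THF, −78 °C; then 13, −78 → 0 °C
Reagents that add atoms: none
Why: Bridgehead lithiation–alkylation of a bicyclo[3.3.1]nonane-trione enol ether; C1–H is the only acidic proton left, and the carbanion is stabilised by the C9 carbonyl and the now doubly activated C2. The cage allows only one configuration at C1.

Step 12
Reactants: 24 protected target
Product: 25 (1S,5S,7S,8R)-3-(3,4-dihydroxybenzoyl)-4-hydroxy-8-methyl-1,5,7-tris(3-methylbut-2-en-1-yl)-8-(4-methylpent-3-en-1-yl)bicyclo[3.3.1]non-3-ene-2,9-dione (target CNP0108469.1)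
Conditions: LiOH·H2O, dioxane/H2O (degassed, Ar), 90 °C; then 1 M HCl, 0 °C (work-up)
Reagents that add atoms: lithium hydroxide, [Li+].[OH-]
Why: Hydroxide adds to C2 and expels methoxide (vinylogous ester hydrolysis), and it also cleaves the two aryl silyl ethers; the product sits as a polyanion that should resist retro-Claisen cleavage. Exclusion of oxygen protects the catechol and the cold, dilute acid work-up avoids prenyl cyclisation.

## Compound list

1 | 2-methylcyclopent-2-en-1-one | CC1=CCCC1=O | starting material
2 | 4-bromo-2-methylbut-1-ene | C=C(C)CCBr | starting material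
3 | (3-methylbut-3-en-1-yl)magnesium bromide | C=C(C)CC[Mg]Br | intermediate (not isolated)
4 | bromomagnesium (S)-2-methyl-3-(3-methylbut-3-en-1-yl)cyclopent-1-en-1-olate | CC1=C(O[Mg]Br)CC[C@@H]1CCC(C)=C | intermediate (not isolated)
5 | (S)-trimethyl{[2-methyl-3-(3-methylbut-3-en-1-yl)cyclopent-1-en-1-yl]oxy}silane | CC1=C(O[Si](C)(C)C)CC[C@@H]1CCC(C)=C | intermediate
6 | 5-iodo-2-methylpent-2-ene | CC(C)=CCCI | starting material
7 | lithium (S)-2-methyl-3-(3-methylbut-3-en-1-yl)cyclopent-1-en-1-olate | [Li]OC1=C(C)[C@@H](CCC(C)=C)CC1 | intermediate (not isolated)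
8 | (2R,3S)-2-methyl-3-(3-methylbut-3-en-1-yl)-2-(4-methylpent-3-en-1-yl)cyclopentan-1-one | CC(C)=CCC[C@]1(C)[C@@H](CCC(C)=C)CCC1=O | intermediate
9 | (2R,3R)-2-methyl-3-(3-methylbut-2-en-1-yl)-2-(4-methylpent-3-en-1-yl)cyclopentan-1-one | CC(C)=CCC[C@]1(C)[C@@H](CC=C(C)C)CCC1=O | intermediate
10 | (E)-3-methoxybut-2-enoic acid | C/C(OC)=C\C(O)=O | starting material
11 | (E)-3-methoxybut-2-enoyl chloride | C/C(OC)=C\C(Cl)=O | intermediate
12 | (2R,3S)-5-[(E)-3-methoxybut-2-enoyl]-2-methyl-3-(3-methylbut-2-en-1-yl)-2-(4-methylpent-3-en-1-yl)cyclopentan-1-one (C5 not fixed) | CC(C)=CCC[C@]1(C)[C@@H](CC=C(C)C)CC(C(=O)/C=C(\C)OC)C1=O | intermediate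
13 | 1-bromo-3-methylbut-2-ene | CC(C)=CCBr | starting material
14 | (2R,3S,5S)-5-[(E)-3-methoxybut-2-enoyl]-2-methyl-3,5-bis(3-methylbut-2-en-1-yl)-2-(4-methylpent-3-en-1-yl)cyclopentan-1-one | CC(C)=CCC[C@]1(C)[C@@H](CC=C(C)C)C[C@](C(=O)/C=C(\C)OC)(CC=C(C)C)C1=O | intermediate
15 | cis-fused ketol 7a-hydroxy-6-methoxy-1-methyl-2,3a-bis(3-methylbut-2-en-1-yl)-1-(4-methylpent-3-en-1-yl)-1,2,3,3a,7,7a-hexahydro-4H-inden-4-one (OH, 3a-prenyl and homoprenyl on one face; ring-A carbons, 2-prenyl and 1-methyl on the other) | CC(C)=CCC[C@]1(C)[C@@H](CC=C(C)C)C[C@@]2(CC=C(C)C)C(=O)C=C(OC)C[C@@]12O | intermediate (not isolated)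
16 | potassium C9-alkoxide of 15 bearing a methoxy(phenyl)-λ3-iodanyl group on C1, iodine anti to the C9–C8 bond | CC(C)=CCC[C@]1(C)[C@@H](CC=C(C)C)C[C@@]2(CC=C(C)C)C(=O)C=C(OC)[C@H](I(OC)c3ccccc3)[C@@]12[O-].[K+] | intermediate (not isolated)
17 | (1R,5S,7S,8R)-2-methoxy-8-methyl-5,7-bis(3-methylbut-2-en-1-yl)-8-(4-methylpent-3-en-1-yl)bicyclo[3.3.1]non-2-ene-4,9-dione | CC(C)=CCC[C@]1(C)[C@@H](CC=C(C)C)C[C@]2(CC=C(C)C)C(=O)[C@H]1C(OC)=CC2=O | intermediate
18 | 3,4-dihydroxybenzoic acid | OC(=O)c1ccc(O)c(O)c1 | starting material
19 | tert-butyldimethylsilyl 3,4-bis[(tert-butyldimethylsilyl)oxy]benzoate | CC(C)(C)[Si](C)(C)OC(=O)c1ccc(O[Si](C)(C)C(C)(C)C)c(O[Si](C)(C)C(C)(C)C)c1 | intermediate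
20 | 3,4-bis[(tert-butyldimethylsilyl)oxy]benzoyl chloride | CC(C)(C)[Si](C)(C)Oc1ccc(C(Cl)=O)cc1O[Si](C)(C)C(C)(C)C | intermediate
21 | 3-lithio derivative of 17 | CC(C)=CCC[C@]1(C)[C@@H](CC=C(C)C)C[C@]2(CC=C(C)C)C(=O)[C@H]1C(OC)=C([Li])C2=O | intermediate (not isolated)
22 | 3-{3,4-bis[(tert-butyldimethylsilyl)oxy]benzoyl} derivative of 17 | CC(C)=CCC[C@]1(C)[C@@H](CC=C(C)C)C[C@]2(CC=C(C)C)C(=O)[C@H]1C(OC)=C(C(=O)c3ccc(O[Si](C)(C)C(C)(C)C)c(O[Si](C)(C)C(C)(C)C)c3)C2=O | intermediate
23 | 1-lithio derivative of 22 | CC(C)=CCC[C@]1(C)[C@@H](CC=C(C)C)C[C@]2(CC=C(C)C)C(=O)[C@@]1([Li])C(OC)=C(C(=O)c3ccc(O[Si](C)(C)C(C)(C)C)c(O[Si](C)(C)C(C)(C)C)c3)C2=O | intermediate (not isolated)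
24 | 3-{3,4-bis[(tert-butyldimethylsilyl)oxy]benzoyl}-2-methoxy-8-methyl-1,5,7-tris(3-methylbut-2-en-1-yl)-8-(4-methylpent-3-en-1-yl)bicyclo[3.3.1]non-2-ene-4,9-dione (stereocentres as in the target) | CC(C)=CCC[C@]1(C)[C@@H](CC=C(C)C)C[C@]2(CC=C(C)C)C(=O)[C@@]1(CC=C(C)C)C(OC)=C(C(=O)c3ccc(O[Si](C)(C)C(C)(C)C)c(O[Si](C)(C)C(C)(C)C)c3)C2=O | intermediate
25 | (1S,5S,7S,8R)-3-(3,4-dihydroxybenzoyl)-4-hydroxy-8-methyl-1,5,7-tris(3-methylbut-2-en-1-yl)-8-(4-methylpent-3-en-1-yl)bicyclo[3.3.1]non-3-ene-2,9-dione | CC(C)=CCC[C@]1(C)[C@@H](CC=C(C)C)C[C@]2(CC=C(C)C)C(=O)[C@@]1(CC=C(C)C)C(=O)C(C(=O)c1ccc(O)c(O)c1)=C2O | target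

## Step count and least certain steps

Total step count: 12. Longest linear sequence: 9 (steps 1, 2, 3, 5, 6, 7, 10, 11, 12). Steps 4 and 8–9 make the two acyl chlorides.

**Step 7 (key step).** The most likely failure is before the shift: an unfavourable aldol equilibrium or methoxide-induced retro-Claisen opening of the non-enolisable 1,3-diketone, so that the oxidant meets open-chain dienolate. A second failure mode is attack of the C9 alkoxide oxygen on C1 (epoxide closure) instead of the carbon shift. The fallback separates ring closure from oxidation and closes ring A without alkoxide. It sets out from 14 and comes back at 17. Dilute HCl in THF hydrolyses the enol ether to the open β-diketone (2R,3S,5S)-2-methyl-3,5-bis(3-methylbut-2-en-1-yl)-2-(4-methylpent-3-en-1-yl)-5-(3-oxobutanoyl)cyclopentan-1-one F1. Excess LDA in THF forms its 1,3-diketone dianion, whose terminal carbon adds to the C9 carbonyl to give the cis-fused hydroxy-dione F2 as a stable diketonate. O-Methylation (Me2SO4, K2CO3) gives isolated 15 together with its enol ether regioisomer F3, which is separated. Pure 15 is then treated with PhI(OAc)2 and KOH in MeOH to give 17.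

**Step 11.** The bridgehead next to quaternary C8 may be deprotonated incompletely or alkylated slowly, and the carbanion or base may attack the electrophilic aroyl enedione instead. If in step 10 the bridgehead were metalated in competition with C3, the same fallback applies. It sets out from 17 and comes back at 24, reversing the order with C3 blocked. LDA with in situ TMSCl gives the 3-(trimethylsilyl) derivative of 17 F4. LiTMP then prenyl bromide 13 gives the 1-prenyl-3-silyl compound F5. TBAF removes the silyl group to give the 1-prenyl C3–H vinylogous ester F6. LiTMP then 20 gives 24.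

**Step 6.** Facial selectivity may be poor because the C7 prenyl group and the C8 homoprenyl chain shield opposite faces, and O-prenylation may compete. The fallback replaces substrate control by catalyst control. It sets out from 12 and comes back at 14. Palladium-catalysed asymmetric allylic alkylation (Pd2(dba)3, chiral diphosphine ligand, allyl acetate) gives the C5-allyl analogue F7 with the face chosen by the ligand. Cross-metathesis with 2-methylbut-2-ene (Ru alkylidene catalyst) converts allyl into prenyl to give 14.

**Step 1.** Enantioinduction on a five-membered α-substituted enone may be insufficient, and uncatalysed 1,2-addition may erode it. The fallback sets C7 by asymmetric conjugate reduction instead of conjugate addition. It sets out from 2 (as Grignard reagent 3) and comes back at 5. Addition of 3 to commercial 3-ethoxycyclopent-2-en-1-one F8 with acidic work-up gives 3-(3-methylbut-3-en-1-yl)cyclopent-2-en-1-one F9. Copper hydride-catalysed asymmetric 1,4-reduction (CuCl, NaOt-Bu, chiral bisphosphine, PMHS) with in situ methylation of the silyl enol ether (MeI, fluoride source) gives trans-(2R,3S)-2-methyl-3-(3-methylbut-3-en-1-yl)cyclopentan-1-one F10. Thermodynamic silylation (TMSCl, NaI, Et3N, MeCN) gives the tetrasubstituted enol ether 5.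

## Further compounds

F1 | step 7 | (2R,3S,5S)-2-methyl-3,5-bis(3-methylbut-2-en-1-yl)-2-(4-methylpent-3-en-1-yl)-5-(3-oxobutanoyl)cyclopentan-1-one | CC(C)=CCC[C@]1(C)[C@@H](CC=C(C)C)C[C@](C(=O)CC(C)=O)(CC=C(C)C)C1=O
F2 | step 7 | cis-fused 7a-hydroxy-1-methyl-2,3a-bis(3-methylbut-2-en-1-yl)-1-(4-methylpent-3-en-1-yl)hexahydro-1H-indene-4,6-dione (configuration as in 15) | CC(C)=CCC[C@]1(C)[C@@H](CC=C(C)C)C[C@@]2(CC=C(C)C)C(=O)CC(=O)C[C@@]12O
F3 | step 7 | cis-fused 7a-hydroxy-4-methoxy-1-methyl-2,3a-bis(3-methylbut-2-en-1-yl)-1-(4-methylpent-3-en-1-yl)-1,2,3,3a,7,7a-hexahydro-6H-inden-6-one (regioisomer of 15) | CC(C)=CCC[C@]1(C)[C@@H](CC=C(C)C)C[C@@]2(CC=C(C)C)C(OC)=CC(=O)C[C@@]12O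
F4 | step 11 | 3-(trimethylsilyl) derivative of 17 | CC(C)=CCC[C@]1(C)[C@@H](CC=C(C)C)C[C@]2(CC=C(C)C)C(=O)[C@H]1C(OC)=C([Si](C)(C)C)C2=O
F5 | step 11 | 2-methoxy-8-methyl-1,5,7-tris(3-methylbut-2-en-1-yl)-8-(4-methylpent-3-en-1-yl)-3-(trimethylsilyl)bicyclo[3.3.1]non-2-ene-4,9-dione | CC(C)=CCC[C@]1(C)[C@@H](CC=C(C)C)C[C@]2(CC=C(C)C)C(=O)[C@@]1(CC=C(C)C)C(OC)=C([Si](C)(C)C)C2=O
F6 | step 11 | 2-methoxy-8-methyl-1,5,7-tris(3-methylbut-2-en-1-yl)-8-(4-methylpent-3-en-1-yl)bicyclo[3.3.1]non-2-ene-4,9-dione | CC(C)=CCC[C@]1(C)[C@@H](CC=C(C)C)C[C@]2(CC=C(C)C)C(=O)[C@@]1(CC=C(C)C)C(OC)=CC2=O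
F7 | step 6 | (2R,3S,5S)-5-allyl-5-[(E)-3-methoxybut-2-enoyl]-2-methyl-3-(3-methylbut-2-en-1-yl)-2-(4-methylpent-3-en-1-yl)cyclopentan-1-one | CC(C)=CCC[C@]1(C)[C@@H](CC=C(C)C)C[C@](C(=O)/C=C(\C)OC)(CC=C)C1=O
F8 | step 1 | 3-ethoxycyclopent-2-en-1-one | CCOC1=CC(=O)CC1
F9 | step 1 | 3-(3-methylbut-3-en-1-yl)cyclopent-2-en-1-one | C=C(C)CCC1=CC(=O)CC1
F10 | step 1 | (2R,3S)-2-methyl-3-(3-methylbut-3-en-1-yl)cyclopentan-1-one | C[C@@H]1[C@@H](CCC(C)=C)CCC1=O
A1 | alternative 1 | 1-methoxy-5-methyl-2,4,6-tris(3-methylbut-2-en-1-yl)-5-(4-methylpent-3-en-1-yl)cyclohex-1-ene (C4 and C5 as C7 and C8 of the target) | COC1=C(CC=C(C)C)C[C@H](CC=C(C)C)[C@@](C)(CCC=C(C)C)C1CC=C(C)C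
A2 | alternative 1 | 8-methyl-1,5,7-tris(3-methylbut-2-en-1-yl)-8-(4-methylpent-3-en-1-yl)bicyclo[3.3.1]nonane-2,4,9-trione (stereocentres as in the target) | CC(C)=CCC[C@]1(C)[C@@H](CC=C(C)C)C[C@]2(CC=C(C)C)C(=O)[C@@]1(CC=C(C)C)C(=O)CC2=O
A3 | alternative 2 | (3,4-dihydroxyphenyl)[2,4,6-trihydroxy-3,5-bis(3-methylbut-2-en-1-yl)phenyl]methanone | CC(C)=CCc1c(O)c(CC=C(C)C)c(O)c(C(=O)c2ccc(O)c(O)c2)c1O
A4 | alternative 2 | [(E)-2-formyl-3,7-dimethylocta-2,6-dien-1-yl] acetate | CC(C)=CCC/C(C)=C(/C=O)COC(C)=O
A5 | alternative 2 | 7-formyl analogue of the target (C7 CHO in place of prenyl) | CC(C)=CCC[C@]1(C)[C@@H](C=O)C[C@]2(CC=C(C)C)C(=O)[C@@]1(CC=C(C)C)C(=O)C(C(=O)c1ccc(O)c(O)c1)=C2O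
A6 | alternative 3 | methyl 3-acetyl-6-methyl-1,3,5-tris(3-methylbut-2-en-1-yl)-6-(4-methylpent-3-en-1-yl)-2-oxocyclohexane-1-carboxylate (stereocentres as in the target) | COC(=O)[C@]1(CC=C(C)C)C(=O)[C@](CC=C(C)C)(C(C)=O)C[C@H](CC=C(C)C)[C@@]1(C)CCC=C(C)C
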